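**Retrosynthetic overview**
- The last step is a chelation-directed cleavage of the 5-O-methyl ether of a 6-hydroxy-5,7-dimethoxy flavanone. No protecting groups are used anywhere in the route.
- The C2–C1' bond comes from an enantioselective dearomative 1,4-arylation of a flat, achiral 3-methoxychromone (a 10π benzo-γ-pyrone) with a ring B arylboronate. The catalyst sets C2, and thermodynamic protonation sets C3 as trans.
- The chromone comes from twofold-symmetric 2,6-dimethoxyhydroquinone, methoxyacetic acid and one carbon of DMF. C-acylation at one of the two equivalent C–H positions is followed by formylative closure.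
- The hydroquinone comes from syringol by oxidation to the para-quinone and reduction. The boronate comes from 2,3-dimethoxyphenol by sterically governed C–H borylation.
- Ring order: rings A and B are bought as arenes, ring C is built as an aromatic γ-pyrone on ring A, and ring C is then dearomatised as ring B is attached.

Assumption: the SMILES decodes as the (2R,3R)-trans isomer, and the (S)-diphosphine is taken to expose the same enone face as in the known cyclohexenone and 4-quinolone additions; if the first run gives the antipode, the (R)-ligand is used.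

**Step 1**
Reactants: 1 2,6-dimethoxyphenol (syringol)
Product: 3 2,6-dimethoxybenzene-1,4-diol, via 2,6-dimethoxy-1,4-benzoquinone 2 (not isolated)
Conditions: Co(salen) (5 mol%), O2 (1 atm), DMF, rt; then aq Na2S2O4, EtOAc, rt, under N2
Reagents that add atoms: dioxygen, O=O
Why: This is a cobalt/O2 phenol-to-para-quinone oxidation (oxidative dearomatisation), which goes para because both ortho positions of syringol are blocked, and dithionite reduction then re-aromatises the quinone to the symmetric hydroquinone; no stereocentre is formed.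

**Step 2**
Reactants: 3 2,6-dimethoxybenzene-1,4-diol; 4 methoxyacetic acid
Product: 7 6-hydroxy-3,5,7-trimethoxy-4H-chromen-4-one, via aryl methoxymethyl ketone 5 (not isolated), via enaminone 6 (not isolated)
Conditions: 4 (1.1 equiv), BF3·OEt2 (solvent), 80 °C, 2 h; then DMF, MsCl, 0 → 60 °C; aq NaOAc work-up
Reagents that add atoms: N,N-dimethylformamide (DMF), CN(C)C=O
Why: Friedel–Crafts/Fries-type C-acylation can only reach the two equivalent ring C–H positions (each ortho to the unhindered OH), after which the boron-chelated ketone is formylated at its α-methylene by the Vilsmeier-type DMF/MsCl iminium salt and the ortho OH displaces Me2NH to close the γ-pyrone, which is the one-pot deoxybenzoin-to-isoflavone protocol (tolerant of free phenols) applied to an α-methoxy ketone; no stereocentre is formed.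

**Step 3**
Reactants: 8 2,3-dimethoxyphenol
Product: 11 2,3-dimethoxy-5-(4,4,5,5-tetramethyl-1,3,2-dioxaborolan-2-yl)phenol, via aryl O-boronate 9 (not isolated), via C,O-diborylated arene 10 (not isolated)
Conditions: B2pin2 (1.2 equiv), [Ir(OMe)(cod)]2 (1.5 mol%), dtbpy (3 mol%), THF, 80 °C; then H2O/MeOH, rt
Reagents that add atoms: bis(pinacolato)diboron (B2pin2), CC1(C)OB(OC1(C)C)B1OC(C)(C)C(C)(C)O1
Why: Iridium-catalysed aromatic C–H borylation is sterically governed, so after in situ O-borylation of the phenol only C5, the single C–H without an ortho substituent in this 1,2,3-trisubstituted ring, is borylated, and the O–B bond hydrolyses on work-up; no stereocentre is formed.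

**Step 4 (key step)**
Reactants: 7 6-hydroxy-3,5,7-trimethoxy-4H-chromen-4-one; 11 2,3-dimethoxy-5-(4,4,5,5-tetramethyl-1,3,2-dioxaborolan-2-yl)phenol
Product: 13 (2R,3R)-6-hydroxy-2-(3-hydroxy-4,5-dimethoxyphenyl)-3,5,7-trimethoxychroman-4-one, via cis C3-epimer 12 (not isolated)
Conditions: 11 (2 equiv), [RhCl(C2H4)2]2 (2.5 mol%), (S)-MeO-F12-BIPHEP [(S)-2,2'-bis[bis(3,4,5-trifluorophenyl)phosphino]-6,6'-dimethoxy-1,1'-biphenyl] (5.5 mol%), K3PO4 (1 equiv), dioxane/H2O 10:1, 50 °C, N2; work-up at pH 5
Reagents that add atoms: none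
Why: Proposed new method: the Hayashi–Miyaura asymmetric 1,4-addition, known for 3-unsubstituted chromones, for N-acyl-4-quinolones and for pinacol boronates made by C–H borylation, is extended here to a 3-methoxychromone, in which the aryl–rhodium species (formed by boron-to-rhodium transmetalation at the hydroxo complex of monovalent rhodium) binds the C2=C3 bond of the flat pyrone on the face left open by the (S)-biaryl diphosphine, syn-carborhodation breaks the pyrone aromaticity and puts the aryl on C2 (2R) to give an oxa-π-allyl rhodium enolate that water protonates, the electron-poor ligand compensates for the deactivated acceptor, and the phosphate/phenoxide buffer epimerises the acidic C3–H so that any kinetically formed cis 12 drains into the diequatorial trans isomer 13.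

**Step 5**
Reactants: 13 (2R,3R)-6-hydroxy-2-(3-hydroxy-4,5-dimethoxyphenyl)-3,5,7-trimethoxychroman-4-one
Product: 15 (2R,3R)-5,6-dihydroxy-2-(3-hydroxy-4,5-dimethoxyphenyl)-3,7-dimethoxychroman-4-one, via tris(dichloroboryl) ether 14 (not isolated)
Conditions: BCl3 (1 M in CH2Cl2, 4 equiv), CH2Cl2, −78 → −20 °C; then H2O, N2
Reagents that add atoms: none
Why: This is a chelation-controlled aryl methyl ether cleavage in which boron held between the C4 carbonyl and the peri oxygen activates only the 5-OMe for chloride attack at low temperature (the selectivity known for 6-hydroxy-5,7-dimethoxyflavonoids), whereas the 7-, 4'-, 5'- and aliphatic 3-OMe groups lack this six-membered chelate; C2 and C3 are not touched and already sit in the thermodynamic trans arrangement.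

**Compound list**
1 | 2,6-dimethoxyphenol (syringol) | COc1cccc(OC)c1O | starting material
2 | 2,6-dimethoxy-1,4-benzoquinone | COC1=CC(=O)C=C(OC)C1=O | intermediate
3 | 2,6-dimethoxybenzene-1,4-diol | COc1cc(O)cc(OC)c1O | intermediate
4 | methoxyacetic acid | COCC(=O)O | starting material
5 | 1-(3,6-dihydroxy-2,4-dimethoxyphenyl)-2-methoxyethan-1-one | COCC(=O)c1c(O)cc(OC)c(O)c1OC | intermediate
6 | (Z)-3-(dimethylamino)-1-(3,6-dihydroxy-2,4-dimethoxyphenyl)-2-methoxyprop-2-en-1-one (labile push–pull alkene) | CN(C)/C=C(\OC)C(=O)c1c(O)cc(OC)c(O)c1OC | intermediate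
7 | 6-hydroxy-3,5,7-trimethoxy-4H-chromen-4-one | COC1=COc2cc(OC)c(O)c(OC)c2C1=O | intermediate
8 | 2,3-dimethoxyphenol | COc1cccc(O)c1OC | starting material
9 | 2-(2,3-dimethoxyphenoxy)-4,4,5,5-tetramethyl-1,3,2-dioxaborolane | COc1cccc(OB2OC(C)(C)C(C)(C)O2)c1OC | intermediate
10 | 2-[2,3-dimethoxy-5-(4,4,5,5-tetramethyl-1,3,2-dioxaborolan-2-yl)phenoxy]-4,4,5,5-tetramethyl-1,3,2-dioxaborolane | COc1cc(B2OC(C)(C)C(C)(C)O2)cc(OB2OC(C)(C)C(C)(C)O2)c1OC | intermediate
11 | 2,3-dimethoxy-5-(4,4,5,5-tetramethyl-1,3,2-dioxaborolan-2-yl)phenol | COc1cc(B2OC(C)(C)C(C)(C)O2)cc(O)c1OC | intermediate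
12 | (2R,3S)-6-hydroxy-2-(3-hydroxy-4,5-dimethoxyphenyl)-3,5,7-trimethoxychroman-4-one (cis) | COc1cc2c(c(OC)c1O)C(=O)[C@@H](OC)[C@@H](c1cc(O)c(OC)c(OC)c1)O2 | intermediate
13 | (2R,3R)-6-hydroxy-2-(3-hydroxy-4,5-dimethoxyphenyl)-3,5,7-trimethoxychroman-4-one (trans) | COc1cc2c(c(OC)c1O)C(=O)[C@H](OC)[C@@H](c1cc(O)c(OC)c(OC)c1)O2 | intermediate
14 | (2R,3R)-5,6-bis(dichloroboryloxy)-2-[3-(dichloroboryloxy)-4,5-dimethoxyphenyl]-3,7-dimethoxychroman-4-one | COc1cc2c(c(OB(Cl)Cl)c1OB(Cl)Cl)C(=O)[C@H](OC)[C@@H](c1cc(OB(Cl)Cl)c(OC)c(OC)c1)O2 | intermediate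
15 | (2R,3R)-5,6-dihydroxy-2-(3-hydroxy-4,5-dimethoxyphenyl)-3,7-dimethoxychroman-4-one (CNP0075601.1) | COc1cc2c(c(O)c1O)C(=O)[C@H](OC)[C@@H](c1cc(O)c(OC)c(OC)c1)O2 | target

**Total step count:** 5. **Longest linear sequence:** 4 (steps 1, 2, 4, 5).

**Steps most likely to fail**

Step 4. The 3-methoxy group may slow carborhodation, and base-induced retro-oxa-Michael opening may erode the ee. The fallback separates C–C bond formation from stereoinduction.
- It sets out from 7 and 11. An oxidative boron-Heck arylation (Pd(OAc)2, 1,10-phenanthroline, O2, DMF, 80 °C) gives the fully aromatic flavone 6-hydroxy-2-(3-hydroxy-4,5-dimethoxyphenyl)-3,5,7-trimethoxy-4H-chromen-4-one F1.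
- The pyrone ring of this flavone is then dearomatised by copper hydride asymmetric conjugate reduction (Cu(OAc)2, DTBM-SEGPHOS, (EtO)2MeSiH, t-BuOH, toluene; NH4F work-up).
- Hydride delivery now sets C2, and protonation with equilibration sets C3 as trans. The fallback comes back to the route at 13.

Step 2. Activated methoxyacetic acid may decarbonylate to a methoxymethyl cation, or it may O-acylate the hydroquinone instead of C-acylating it. The fallback uses a nitrile electrophile, which can do neither.
- It sets out from 3. A Hoesch reaction with methoxyacetonitrile (ZnCl2, HCl gas, Et2O, 0 °C) precipitates 1-(3,6-dihydroxy-2,4-dimethoxyphenyl)-2-methoxyethan-1-iminium chloride F2.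
- Hot water hydrolyses this salt to ketone 5, which is now isolated and purified.
- Ring closure with HC(OEt)3, pyridine and catalytic piperidine at 120 °C comes back to the route at 7.

Step 5. The boron bound at the 3'-oxygen or the 6-oxygen may also cleave the neighbouring 4'-OMe or 7-OMe. The fallback moves the demethylation ahead of ring B.
- It sets out from 7. AlCl3 in MeCN at 50 °C gives 5,6-dihydroxy-3,7-dimethoxy-4H-chromen-4-one F3.
- BnBr, K2CO3 and DMF give 5,6-bis(benzyloxy)-3,7-dimethoxy-4H-chromen-4-one F4.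
- The arylation of step 4 with 11 gives (2R,3R)-5,6-bis(benzyloxy)-2-(3-hydroxy-4,5-dimethoxyphenyl)-3,7-dimethoxychroman-4-one F5.
- Neutral hydrogenolysis (H2, Pd/C, EtOAc) comes back to the route at 15.

**Further compounds**
F1 | step 4 | 6-hydroxy-2-(3-hydroxy-4,5-dimethoxyphenyl)-3,5,7-trimethoxy-4H-chromen-4-one | COC1=C(Oc2cc(OC)c(O)c(OC)c2C1=O)c1cc(O)c(OC)c(OC)c1
F2 | step 2 | 1-(3,6-dihydroxy-2,4-dimethoxyphenyl)-2-methoxyethan-1-iminium chloride | COCC(=[NH2+])c1c(O)cc(OC)c(O)c1OC.[Cl-]
F3 | step 5 | 5,6-dihydroxy-3,7-dimethoxy-4H-chromen-4-one | COC1=COc2cc(OC)c(O)c(O)c2C1=O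
F4 | step 5 | 5,6-bis(benzyloxy)-3,7-dimethoxy-4H-chromen-4-one | COC1=COc2cc(OC)c(OCc3ccccc3)c(OCc3ccccc3)c2C1=O
F5 | step 5 | (2R,3R)-5,6-bis(benzyloxy)-2-(3-hydroxy-4,5-dimethoxyphenyl)-3,7-dimethoxychroman-4-one | COc1cc2c(c(OCc3ccccc3)c1OCc1ccccc1)C(=O)[C@H](OC)[C@@H](c1cc(O)c(OC)c(OC)c1)O2
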